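**Plan**

- Numbering: ring C1 (OH), C2 (CH3), C4 (OH), C6 (chain); chain C1' (benzylic) to C16' (CH2OH). Retrosynthetic cuts, in order: the C4–O bond (hydroquinone ← quinone ← C4–H phenol), the C6–C1' bond (ortho-C-allylation of 2-methylphenol), C1'–C2' together with C3'–CH3 (alkyne methylalumination and hydroxymethylation), C4'–C5' (propargyl addition to a C5'–C16' enal), and the C16'–O bond (allylic hydroxylation of farnesol).
- Forward: farnesol is hydroxylated at its terminal E-methyl group, converted into the 12-silyloxy enal, propargylated, carbometallated to the C1'–C16' allylic alcohol, brominated, joined to the purchased arene, desilylated, oxidised to the para-quinone and reduced. The benzene ring is bought; no ring is formed.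
- Stereochemistry: C5' (S) comes from a chiral phosphoric acid-controlled allenylboration; 2'E from syn-methylalumination with retentive C–C bond formation; 6'E and 10'E from (2E,6E)-farnesol; 14'E from the E-selective SeO2 oxidation.
- Enabling feature: in the benzene ring the oxygen on C1 has C2 (methyl) and C6 (chain) as its ortho neighbours, so C4, para to it, is the only hydrogen-bearing ring carbon conjugated with that oxygen. An oxidant acting through the phenoxyl radical can therefore place the second oxygen only at C4 of the intact 2-methyl-6-alkylphenol.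

Key step: step 12

Assumption: the (S)-configured phosphoric acid is taken to deliver the propargyl group to the Si face of the enal made in step 5, the mirror image of the Re-face delivery of the (R)-acid to aryl aldehydes; if the enal responds with the opposite sense, the (R)-acid is used and nothing else changes.

Abbreviations: TBS = tert-butyldimethylsilyl, TBDPS = tert-butyldiphenylsilyl, SEM = 2-(trimethylsilyl)ethoxymethyl.

**Step 1**
Reactants: 1 (2E,6E)-farnesol
Product: 2 (2E,6E)-farnesyl acetate
Conditions: Ac2O, Et3N, 4-(dimethylamino)pyridine (cat.), CH2Cl2, 0 °C to rt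
Reagents that add atoms: acetic anhydride, CC(=O)OC(C)=O
Why: Nucleophile-catalysed O-acylation of a primary allylic alcohol is routine, and the acetate both masks C1–OH and makes the 2,3-alkene electron-poorer so that the allylic oxidation of step 2 goes to the far end of the chain.

**Step 2**
Reactants: 2 (2E,6E)-farnesyl acetate
Product: 3 (2E,6E,10E)-12-hydroxy-3,7,11-trimethyldodeca-2,6,10-trien-1-yl acetate
Conditions: SeO2 (0.1 equiv), t-BuOOH (70% aq., 3 equiv), salicylic acid (0.1 equiv), CH2Cl2, 0 °C to rt, stopped at partial conversion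
Reagents that add atoms: selenium dioxide, O=[Se]=O (catalytic oxygen carrier); tert-butyl hydroperoxide, CC(C)(C)OO (stoichiometric oxygen source)
Why: Catalytic SeO2 allylic hydroxylation (ene reaction followed by a [2,3]-sigmatropic shift) attacks the most electron-rich, least hindered trisubstituted alkene at its E-methyl group and should give the 10E primary allylic alcohol that becomes C16'–OH, with unreacted 2 recycled and any over-oxidised enal removed by chromatography.

**Step 3**
Reactants: 3 (2E,6E,10E)-12-hydroxy-3,7,11-trimethyldodeca-2,6,10-trien-1-yl acetate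
Product: 4 (2E,6E,10E)-12-(tert-butyldiphenylsilyloxy)-3,7,11-trimethyldodeca-2,6,10-trien-1-yl acetate
Conditions: t-BuPh2SiCl, imidazole, CH2Cl2, 0 °C to rt
Reagents that add atoms: tert-butyldiphenylsilyl chloride, CC(C)(C)[Si](Cl)(c1ccccc1)c1ccccc1
Why: Silylation of the only free hydroxyl is standard, and the TBDPS ether should survive methanolysis, oxoammonium oxidation, organoaluminium reagents and sodium phenoxide yet fall to fluoride at the end.

**Step 4**
Reactants: 4 (2E,6E,10E)-12-(tert-butyldiphenylsilyloxy)-3,7,11-trimethyldodeca-2,6,10-trien-1-yl acetate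
Product: 5 (2E,6E,10E)-12-(tert-butyldiphenylsilyloxy)-3,7,11-trimethyldodeca-2,6,10-trien-1-ol
Conditions: K2CO3 (0.3 equiv), MeOH, rt
Reagents that add atoms: none
Why: Base-catalysed transesterification with methanol frees C1–OH without touching the silyl ether or the alkenes.

**Step 5**
Reactants: 5 (2E,6E,10E)-12-(tert-butyldiphenylsilyloxy)-3,7,11-trimethyldodeca-2,6,10-trien-1-ol
Product: 6 (2E,6E,10E)-12-(tert-butyldiphenylsilyloxy)-3,7,11-trimethyldodeca-2,6,10-trienal
Conditions: PhI(OAc)2 (1.1 equiv), 2,2,6,6-tetramethylpiperidin-1-oxyl (0.1 equiv), CH2Cl2, rt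
Reagents that add atoms: none
Why: Oxoammonium-mediated oxidation of a primary allylic alcohol stops at the enal and is known to leave the geometry of the conjugated alkene unchanged, while the silyl ether is inert.

**Step 6**
Reactants: 6 (2E,6E,10E)-12-(tert-butyldiphenylsilyloxy)-3,7,11-trimethyldodeca-2,6,10-trienal; 7 allenylboronic acid pinacol ester
Product: 9 (4S,5E,9E,13E)-15-(tert-butyldiphenylsilyloxy)-6,10,14-trimethylpentadeca-5,9,13-trien-1-yn-4-ol, via pinacol borate 8 (not isolated)
Conditions: (S)-3,3'-bis(2,4,6-triisopropylphenyl)-1,1'-binaphthyl-2,2'-diyl hydrogen phosphate [(S)-TRIP, 10 mol%], 4 Å molecular sieves, toluene, −20 °C; aq. NaHCO3 work-up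
Reagents that add atoms: none
Why: In this chiral Brønsted acid-catalysed allenylboration (asymmetric propargylation) the allenyl group is transferred through a closed six-membered transition state with allylic transposition, so only the homopropargylic alcohol forms, and the phosphate, bound to the pseudoaxial boronate oxygen and the formyl hydrogen, should expose the Si face of the aldehyde and set C5' as S.

**Step 7**
Reactants: 9 (4S,5E,9E,13E)-15-(tert-butyldiphenylsilyloxy)-6,10,14-trimethylpentadeca-5,9,13-trien-1-yn-4-ol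
Product: 10 (4S,5E,9E,13E)-4-(tert-butyldimethylsilyloxy)-15-(tert-butyldiphenylsilyloxy)-6,10,14-trimethylpentadeca-5,9,13-trien-1-yne
Conditions: t-BuMe2SiCl, imidazole, DMF, rt
Reagents that add atoms: tert-butyldimethylsilyl chloride, CC(C)(C)[Si](C)(C)Cl
Why: Standard silylation protects the secondary allylic alcohol against the organoaluminium reagent, the sulfonylation and the phenoxide of the following steps without affecting the stereocentre.

**Step 8**
Reactants: 10 (4S,5E,9E,13E)-4-(tert-butyldimethylsilyloxy)-15-(tert-butyldiphenylsilyloxy)-6,10,14-trimethylpentadeca-5,9,13-trien-1-yne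
Product: 13 (2E,5S,6E,10E,14E)-5-(tert-butyldimethylsilyloxy)-16-(tert-butyldiphenylsilyloxy)-3,7,11,15-tetramethylhexadeca-2,6,10,14-tetraen-1-ol, via alkenylalane 11 (not isolated), via aluminium alkoxide 12 (not isolated)
Conditions: Me3Al (3 equiv), Cp2ZrCl2 (0.5 equiv), CH2Cl2, 0 °C to rt; volatiles removed; (CH2O)n (excess), THF, 0 °C to rt; aq. potassium sodium tartrate work-up
Reagents that add atoms: trimethylaluminium, C[Al](C)C (the methyl group on C3'); formaldehyde as paraformaldehyde, C=O (C1' and its oxygen)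
Why: Zirconium-catalysed methylalumination of the terminal alkyne (Negishi carboalumination) adds methyl and aluminium syn with methyl at the internal carbon, and C-hydroxymethylation of alkenylalane 11 with formaldehyde goes with retention, so the 2E alkene should result while the trisubstituted alkenes and silyl ethers stay inert.

**Step 9**
Reactants: 13 (2E,5S,6E,10E,14E)-5-(tert-butyldimethylsilyloxy)-16-(tert-butyldiphenylsilyloxy)-3,7,11,15-tetramethylhexadeca-2,6,10,14-tetraen-1-ol
Product: 15 (2E,5S,6E,10E,14E)-1-bromo-5-(tert-butyldimethylsilyloxy)-16-(tert-butyldiphenylsilyloxy)-3,7,11,15-tetramethylhexadeca-2,6,10,14-tetraene, via allylic mesylate 14 (not isolated)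
Conditions: MsCl, Et3N, THF, −40 °C; then LiBr (THF solution), −40 to 0 °C; used crude at once
Reagents that add atoms: lithium bromide, [Li+].[Br-]
Why: Sulfonylation followed by SN2 displacement with bromide under cold, non-acidic conditions is the usual way to polyprenyl bromides and should keep the 2E geometry and both silyl ethers.

**Step 10**
Reactants: 15 (2E,5S,6E,10E,14E)-1-bromo-5-(tert-butyldimethylsilyloxy)-16-(tert-butyldiphenylsilyloxy)-3,7,11,15-tetramethylhexadeca-2,6,10,14-tetraene; 16 2-methylphenol
Product: 18 2-[(2E,5S,6E,10E,14E)-5-(tert-butyldimethylsilyloxy)-16-(tert-butyldiphenylsilyloxy)-3,7,11,15-tetramethylhexadeca-2,6,10,14-tetraen-1-yl]-6-methylphenol, via sodium 2-methylphenoxide 17 (not isolated)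
Conditions: 16 (3 equiv), NaH (2.8 equiv), toluene, 0 °C to rt; then 15 in toluene, rt, dark
Reagents that add atoms: none
Why: C-alkylation of an ambident sodium phenoxide in a non-polar medium, where the tightly bound cation shields oxygen and directs the primary allylic bromide to the adjacent carbon, should join C1' to the only ortho carbon that can rearomatise (C6) by SN2 with retention of 2E, and the excess of cheap phenoxide limits double allylation.

**Step 11**
Reactants: 18 2-[(2E,5S,6E,10E,14E)-5-(tert-butyldimethylsilyloxy)-16-(tert-butyldiphenylsilyloxy)-3,7,11,15-tetramethylhexadeca-2,6,10,14-tetraen-1-yl]-6-methylphenol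
Product: 19 2-[(2E,5S,6E,10E,14E)-5,16-dihydroxy-3,7,11,15-tetramethylhexadeca-2,6,10,14-tetraen-1-yl]-6-methylphenol
Conditions: Bu4NF (3 equiv), THF, 0 °C to rt; aq. NH4Cl work-up
Reagents that add atoms: none
Why: Fluoride-driven cleavage of both silyl ethers needs no acid, so the allylic carbinols should not ionise and the ortho-allylphenol should not close to a chroman.

**Step 12**
Reactants: 19 2-[(2E,5S,6E,10E,14E)-5,16-dihydroxy-3,7,11,15-tetramethylhexadeca-2,6,10,14-tetraen-1-yl]-6-methylphenol
Product: 22 2-[(2E,5S,6E,10E,14E)-5,16-dihydroxy-3,7,11,15-tetramethylhexadeca-2,6,10,14-tetraen-1-yl]-6-methyl-1,4-benzoquinone, via phenoxyl radical 20 (not isolated), via dienone adduct 21 (not isolated)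
Conditions: (KSO3)2NO (3 equiv), aq. KH2PO4 (pH about 6), acetone/H2O, 0 °C to rt
Reagents that add atoms: potassium nitrosodisulfonate, [K+].[K+].[O]N(S(=O)(=O)[O-])S(=O)(=O)[O-] (the oxygen on C4)
Why: The persistent radical dianion of (KSO3)2NO abstracts the phenolic hydrogen of 19 (phenoxyl radical 20, with HON(SO3K)2 as co-product), and a second equivalent couples through its oxygen with the ring carbon para to the C1 oxygen to give dienone 21, which loses HN(SO3K)2 and so forms the C4=O bond of quinone 22. This is the Teuber oxidation, the standard conversion of 2,6-dialkylphenols with a free para position into 1,4-benzoquinones. No ring is closed and no stereocentre is created; C5' is remote from the ring and is not touched. The step needs para rather than ortho oxygenation, which is secured because C2 carries the methyl group and C6 the chain, so that C4 is the only hydrogen-bearing carbon with spin density. It also needs the phenol to react in the presence of four trisubstituted alkenes and two allylic alcohols, which follows from the reagent being too weak a hydrogen abstractor for C–H or alcoholic O–H bonds at these temperatures. The KH2PO4 buffer holds the medium near neutrality, so the allylic carbinols should not ionise and the ortho-allyl quinone should not isomerise to a chromenol.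

**Step 13**
Reactants: 22 2-[(2E,5S,6E,10E,14E)-5,16-dihydroxy-3,7,11,15-tetramethylhexadeca-2,6,10,14-tetraen-1-yl]-6-methyl-1,4-benzoquinone
Product: 23 2-[(2E,5S,6E,10E,14E)-5,16-dihydroxy-3,7,11,15-tetramethylhexadeca-2,6,10,14-tetraen-1-yl]-6-methylbenzene-1,4-diol (CNP0151872.1)
Conditions: Na2S2O4 (aq., excess), EtOAc/H2O (degassed), rt, argon
Reagents that add atoms: none
Why: Two-electron reduction of a 1,4-benzoquinone by dithionite in a two-phase system is fast at near-neutral pH, leaves alkenes and allylic alcohols alone, and delivers the air-sensitive hydroquinone directly into the organic layer under argon.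

**Compound list**

1 | (2E,6E)-farnesol | CC(C)=CCC/C(C)=C/CC/C(C)=C/CO | starting material
2 | (2E,6E)-farnesyl acetate | CC(C)=CCC/C(C)=C/CC/C(C)=C/COC(C)=O | intermediate
3 | (2E,6E,10E)-12-hydroxy-3,7,11-trimethyldodeca-2,6,10-trien-1-yl acetate | C/C(CO)=C\CC/C(C)=C/CC/C(C)=C/COC(C)=O | intermediate
4 | (2E,6E,10E)-12-(tert-butyldiphenylsilyloxy)-3,7,11-trimethyldodeca-2,6,10-trien-1-yl acetate | C/C(CO[Si](c1ccccc1)(c1ccccc1)C(C)(C)C)=C\CC/C(C)=C/CC/C(C)=C/COC(C)=O | intermediate
5 | (2E,6E,10E)-12-(tert-butyldiphenylsilyloxy)-3,7,11-trimethyldodeca-2,6,10-trien-1-ol | C/C(CO[Si](c1ccccc1)(c1ccccc1)C(C)(C)C)=C\CC/C(C)=C/CC/C(C)=C/CO | intermediate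
6 | (2E,6E,10E)-12-(tert-butyldiphenylsilyloxy)-3,7,11-trimethyldodeca-2,6,10-trienal | C/C(CO[Si](c1ccccc1)(c1ccccc1)C(C)(C)C)=C\CC/C(C)=C/CC/C(C)=C/C=O | intermediate
7 | allenylboronic acid pinacol ester | C=C=CB1OC(C)(C)C(C)(C)O1 | starting material
8 | O-pinacolboryl derivative (borate ester) of alcohol 9, formed in the flask | C/C(CO[Si](c1ccccc1)(c1ccccc1)C(C)(C)C)=C\CC/C(C)=C/CC/C(C)=C/[C@@H](OB1OC(C)(C)C(C)(C)O1)CC#C | intermediate
9 | (4S,5E,9E,13E)-15-(tert-butyldiphenylsilyloxy)-6,10,14-trimethylpentadeca-5,9,13-trien-1-yn-4-ol | C/C(CO[Si](c1ccccc1)(c1ccccc1)C(C)(C)C)=C\CC/C(C)=C/CC/C(C)=C/[C@@H](O)CC#C | intermediate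
10 | (4S,5E,9E,13E)-4-(tert-butyldimethylsilyloxy)-15-(tert-butyldiphenylsilyloxy)-6,10,14-trimethylpentadeca-5,9,13-trien-1-yne | C/C(CO[Si](c1ccccc1)(c1ccccc1)C(C)(C)C)=C\CC/C(C)=C/CC/C(C)=C/[C@@H](O[Si](C)(C)C(C)(C)C)CC#C | intermediate
11 | dimethyl[(1E,4S,5E,9E,13E)-4-(tert-butyldimethylsilyloxy)-15-(tert-butyldiphenylsilyloxy)-2,6,10,14-tetramethylpentadeca-1,5,9,13-tetraen-1-yl]alane, formed in the flask | C/C(CO[Si](c1ccccc1)(c1ccccc1)C(C)(C)C)=C\CC/C(C)=C/CC/C(C)=C/[C@@H](O[Si](C)(C)C(C)(C)C)C/C(C)=C/[Al](C)C | intermediate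
12 | dimethylaluminium alkoxide of alcohol 13, formed in the flask | C/C(CO[Si](c1ccccc1)(c1ccccc1)C(C)(C)C)=C\CC/C(C)=C/CC/C(C)=C/[C@@H](O[Si](C)(C)C(C)(C)C)C/C(C)=C/CO[Al](C)C | intermediate
13 | (2E,5S,6E,10E,14E)-5-(tert-butyldimethylsilyloxy)-16-(tert-butyldiphenylsilyloxy)-3,7,11,15-tetramethylhexadeca-2,6,10,14-tetraen-1-ol | C/C(CO[Si](c1ccccc1)(c1ccccc1)C(C)(C)C)=C\CC/C(C)=C/CC/C(C)=C/[C@@H](O[Si](C)(C)C(C)(C)C)C/C(C)=C/CO | intermediate
14 | methanesulfonate of alcohol 13, formed in the flask | C/C(CO[Si](c1ccccc1)(c1ccccc1)C(C)(C)C)=C\CC/C(C)=C/CC/C(C)=C/[C@@H](O[Si](C)(C)C(C)(C)C)C/C(C)=C/COS(C)(=O)=O | intermediate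
15 | (2E,5S,6E,10E,14E)-1-bromo-5-(tert-butyldimethylsilyloxy)-16-(tert-butyldiphenylsilyloxy)-3,7,11,15-tetramethylhexadeca-2,6,10,14-tetraene | C/C(CO[Si](c1ccccc1)(c1ccccc1)C(C)(C)C)=C\CC/C(C)=C/CC/C(C)=C/[C@@H](O[Si](C)(C)C(C)(C)C)C/C(C)=C/CBr | intermediate
16 | 2-methylphenol | Cc1ccccc1O | starting material
17 | sodium 2-methylphenoxide, formed in the flask | Cc1ccccc1[O-].[Na+] | intermediate
18 | 2-[(2E,5S,6E,10E,14E)-5-(tert-butyldimethylsilyloxy)-16-(tert-butyldiphenylsilyloxy)-3,7,11,15-tetramethylhexadeca-2,6,10,14-tetraen-1-yl]-6-methylphenol | C/C(CO[Si](c1ccccc1)(c1ccccc1)C(C)(C)C)=C\CC/C(C)=C/CC/C(C)=C/[C@@H](O[Si](C)(C)C(C)(C)C)C/C(C)=C/Cc1cccc(C)c1O | intermediate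
19 | 2-[(2E,5S,6E,10E,14E)-5,16-dihydroxy-3,7,11,15-tetramethylhexadeca-2,6,10,14-tetraen-1-yl]-6-methylphenol | C/C(=C\CC/C(C)=C/CC/C(C)=C/[C@@H](O)C/C(C)=C/Cc1cccc(C)c1O)CO | intermediate
20 | phenoxyl radical of 19, formed in the flask | C/C(=C\CC/C(C)=C/CC/C(C)=C/[C@@H](O)C/C(C)=C/Cc1cccc(C)c1[O])CO | intermediate
21 | dipotassium salt of the 4-[bis(sulfonato)aminooxy]cyclohexa-2,5-dien-1-one adduct derived from 19 (both C4 epimers), formed in the flask | C/C(=C\CC/C(C)=C/CC/C(C)=C/[C@@H](O)C/C(C)=C/CC1=CC(ON(S(=O)(=O)[O-])S(=O)(=O)[O-])C=C(C)C1=O)CO.[K+].[K+] | intermediate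
22 | 2-[(2E,5S,6E,10E,14E)-5,16-dihydroxy-3,7,11,15-tetramethylhexadeca-2,6,10,14-tetraen-1-yl]-6-methyl-1,4-benzoquinone | C/C(=C\CC/C(C)=C/CC/C(C)=C/[C@@H](O)C/C(C)=C/CC1=CC(=O)C=C(C)C1=O)CO | intermediate
23 | 2-[(2E,5S,6E,10E,14E)-5,16-dihydroxy-3,7,11,15-tetramethylhexadeca-2,6,10,14-tetraen-1-yl]-6-methylbenzene-1,4-diol (CNP0151872.1) | C/C(=C\CC/C(C)=C/CC/C(C)=C/[C@@H](O)C/C(C)=C/Cc1cc(O)cc(C)c1O)CO | target

**Step count and risks**

Total step count: 13. Longest linear sequence: 13 steps, from farnesol 1 to 23; 7 and 16 are bought and enter directly.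

Steps most likely to fail:

Step 10. The phenoxide is ambident, so O-allylation, allylation at the para carbon and a second allylation of the product can compete with attack at C6, and the allylic bromide can eliminate or transpose on long contact with the basic slurry. The fallback fixes the site of bond formation with a halogen; it sets out from bromide 15 and comes back to the route at 19. Commercial 2-bromo-6-methylphenol (Cc1cccc(Br)c1O) is protected with 2-(trimethylsilyl)ethoxymethyl chloride and i-Pr2NEt in CH2Cl2 to give [2-[(2-bromo-6-methylphenoxy)methoxy]ethyl]trimethylsilane F1. Bromine–lithium exchange (n-BuLi, THF, −78 °C) and copper-catalysed coupling (CuBr·SMe2, 10 mol%) with 15 at the primary allylic carbon should give the SEM ether of phenol 18 F2. Bu4NF in THF/N,N'-dimethylpropyleneurea at 50 °C then removes the SEM group together with both silyl ethers and delivers 19, which enters step 12.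

Step 6. Addition to the deactivated β,β-disubstituted enal may be slow, facial discrimination may be insufficient or of the opposite sense, and the acid may cause E/Z drift of the enal over long reaction times. The fallback replaces catalyst control by a kinetic resolution; it sets out from 6 and comes back at 9. Allenylboration of 6 with 7 under achiral catalysis (diphenyl hydrogen phosphate, toluene, rt) and hydrolytic work-up gives racemic 15-(tert-butyldiphenylsilyloxy)-6,10,14-trimethylpentadeca-5,9,13-trien-1-yn-4-ol F3. Acylation with vinyl acetate and immobilised Candida antarctica lipase B in hexane at 30 °C should, by the usual preference of lipases for the secondary alcohol whose large group (here the alkenyl chain) outranks the small one (the propargyl CH2), convert the 4R enantiomer into the (4R)-acetate F4. This is separated by chromatography from unreacted (4S)-alcohol 9, which continues with step 7.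

Step 8. The Lewis acidic aluminium and zirconium species may ionise the allylic silyl ether at C5' (elimination or loss of configuration), regiocontrol of the methylalumination may be incomplete, and capture of the alkenylalane by formaldehyde may be sluggish so that protonolysis to the 2-methyl-1-alkene takes over. The fallback builds the trisubstituted alkene without a Lewis acid; it sets out from 10 and comes back at 13. C-Hydroxymethylation of the terminal alkyne (n-BuLi, THF, −78 °C; then (CH2O)n) gives (5S,6E,10E,14E)-5-(tert-butyldimethylsilyloxy)-16-(tert-butyldiphenylsilyloxy)-7,11,15-trimethylhexadeca-6,10,14-trien-2-yn-1-ol F5. Hydroxyl-directed trans-hydroalumination with NaAlH2(OCH2CH2OMe)2 in THF at 0 °C and iodinolysis (I2, −78 °C) gives (2Z,5S,6E,10E,14E)-3-iodo-5-(tert-butyldimethylsilyloxy)-16-(tert-butyldiphenylsilyloxy)-7,11,15-trimethylhexadeca-2,6,10,14-tetraen-1-ol F6. Me2CuLi in Et2O at 0 °C replaces iodine by methyl with retention and should give 13 with the 2E geometry.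

**Further compounds**

F1 | step 10 | [2-[(2-bromo-6-methylphenoxy)methoxy]ethyl]trimethylsilane (SEM ether of 2-bromo-6-methylphenol) | Cc1cccc(Br)c1OCOCC[Si](C)(C)C
F2 | step 10 | 2-(trimethylsilyl)ethoxymethyl ether of phenol 18 | C/C(CO[Si](c1ccccc1)(c1ccccc1)C(C)(C)C)=C\CC/C(C)=C/CC/C(C)=C/[C@@H](O[Si](C)(C)C(C)(C)C)C/C(C)=C/Cc1cccc(C)c1OCOCC[Si](C)(C)C
F3 | step 6 | racemic (5E,9E,13E)-15-(tert-butyldiphenylsilyloxy)-6,10,14-trimethylpentadeca-5,9,13-trien-1-yn-4-ol | C/C(CO[Si](c1ccccc1)(c1ccccc1)C(C)(C)C)=C\CC/C(C)=C/CC/C(C)=C/C(O)CC#C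
F4 | step 6 | (4R,5E,9E,13E)-15-(tert-butyldiphenylsilyloxy)-6,10,14-trimethylpentadeca-5,9,13-trien-1-yn-4-yl acetate | C/C(CO[Si](c1ccccc1)(c1ccccc1)C(C)(C)C)=C\CC/C(C)=C/CC/C(C)=C/[C@H](OC(C)=O)CC#C
F5 | step 8 | (5S,6E,10E,14E)-5-(tert-butyldimethylsilyloxy)-16-(tert-butyldiphenylsilyloxy)-7,11,15-trimethylhexadeca-6,10,14-trien-2-yn-1-ol | C/C(CO[Si](c1ccccc1)(c1ccccc1)C(C)(C)C)=C\CC/C(C)=C/CC/C(C)=C/[C@@H](O[Si](C)(C)C(C)(C)C)CC#CCO
F6 | step 8 | (2Z,5S,6E,10E,14E)-3-iodo-5-(tert-butyldimethylsilyloxy)-16-(tert-butyldiphenylsilyloxy)-7,11,15-trimethylhexadeca-2,6,10,14-tetraen-1-ol | C/C(CO[Si](c1ccccc1)(c1ccccc1)C(C)(C)C)=C\CC/C(C)=C/CC/C(C)=C/[C@@H](O[Si](C)(C)C(C)(C)C)C/C(I)=C/CO
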